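**Retrosynthetic overview**
1. Ester C–O bond: target 18 comes from diol 14 and O-acetyl isovanillic acid 16 (acylation with retention at C4, then phenol release).
2. The C4 hydroxyl comes from allylic C–H hydroxylation of 13; the C7 carbinol comes from methyl addition to ketone 12.
3. Both rings of 12 (six- and seven-membered) are formed in one operation by an amine-catalysed enantioselective intramolecular Diels–Alder reaction of the acyclic trienone 9, which sets C1 and C6.
4. Trienone 9 comes from ester 7 (vinyl ketone), aldehyde 5 (diene by olefination) and alkylation of isobutyronitrile 1 with bromo orthoester 2 (quaternary C11).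

Assumption: bicyclic compounds carry himachalane numbering (C1 and C6 ring-fusion carbons, C2=C3 alkene with the C3 methyl, C4 the ester carbon, C7 the tertiary carbinol carbon, C11 the gem-dimethyl carbon); α is the face of H-1 and H-6. The target is cis-fused with 4-O α, 7-OH β, i.e. (1S,4R,6R,7S).

**Step 1**
Reactants: 1 2-methylpropanenitrile; 2 4-bromo-1,1,1-trimethoxybutane
Product: 3 6,6,6-trimethoxy-2,2-dimethylhexanenitrile
Conditions: LiN(i-Pr)2, THF, −78 °C; then 2, −78 °C to rt
Reagents that add atoms: none
Why: α-Alkylation of the lithiated nitrile (SN2 at the primary bromide) builds the quaternary C11, and the orthoester is inert to the base and masks the later C7 carboxyl.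

**Step 2**
Reactants: 3 6,6,6-trimethoxy-2,2-dimethylhexanenitrile
Product: 5 methyl 5,5-dimethyl-6-oxohexanoate, via N-aluminio aldimine 4 (not isolated)
Conditions: i-Bu2AlH, toluene, −78 °C; then 1 M HCl, THF, 0 °C to rt
Reagents that add atoms: water, O
Why: Nitrile-to-aldehyde reduction stops at the N-aluminio aldimine (the orthoester does not react at −78 °C), and acidic hydrolysis then converts the imine to the aldehyde and the orthoester to the methyl ester.

**Step 3**
Reactants: 5 methyl 5,5-dimethyl-6-oxohexanoate; 6 diethyl (2-methylprop-2-en-1-yl)phosphonate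
Product: 7 methyl (6E)-5,5,8-trimethylnona-6,8-dienoate
Conditions: 6, n-BuLi, THF/DMPU, −78 °C; then 5, −78 °C to rt
Reagents that add atoms: none
Why: Horner–Wadsworth–Emmons olefination of the non-enolisable neopentyl aldehyde with the allylic phosphonate anion gives the (E)-diene (the tert-alkyl group enforces E), and the methyl ester does not react at low temperature.

**Step 4**
Reactants: 7 methyl (6E)-5,5,8-trimethylnona-6,8-dienoate
Product: 9 (8E)-7,7,10-trimethylundeca-1,8,10-trien-3-one, via Weinreb amide 8 (not isolated)
Conditions: MeNH(OMe)·HCl, i-PrMgCl, THF, −20 °C; then CH2=CHMgBr, 0 °C; inverse quench into cold 1 M HCl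
Reagents that add atoms: vinylmagnesium bromide, C=C[Mg]Br
Why: One-pot ester aminolysis to the Weinreb amide followed by Grignard addition gives the vinyl ketone, because the chelated tetrahedral intermediate blocks over-addition and the acidic inverse quench prevents aza-Michael addition of the released amine.

**Step 5**
Reactants: 9 (8E)-7,7,10-trimethylundeca-1,8,10-trien-3-one
Product: 12 (1S,6R)-14-norhimachal-2-en-7-one, via vinyl iminium perchlorate 10 (not isolated), via adduct iminium perchlorate 11 (not isolated)
Conditions: (2S,5S)-5-benzyl-3-methyl-2-(5-methylfuran-2-yl)imidazolidin-4-one·HClO4 (20 mol %), EtOH/H2O 19:1, 0.05 M, 0 °C, 48 h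
Reagents that add atoms: none
Why: Proposed new method: an iminium-catalysed enantioselective type 1 intramolecular Diels–Alder reaction of an alkyl vinyl ketone that closes a seven-membered ring, in which condensation of the chiral secondary ammonium salt with the ketone gives vinyl iminium ion 10, whose lowered LUMO lets the tethered 1,3-dialkyl diene add at 0 °C through the endo transition state (iminium carbon of the tether under the diene) that gives the cis ring fusion, the benzyl arm of the catalyst blocks one face of the vinyl group so that C1 and C6 are expected as (1S,6R), and hydrolysis of adduct iminium 11 returns the catalyst; the closest known reaction types are the intermolecular imidazolidinone-catalysed Diels–Alder reaction of ethyl vinyl ketone with acyclic dienes, the imidazolidinone-catalysed intramolecular Diels–Alder reaction of trienals to five- and six-membered carbocycles, and the racemic thermal or Lewis-acid intramolecular Diels–Alder reaction of 1,7,9-trien-3-ones and their homologues.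

**Step 6**
Reactants: 12 (1S,6R)-14-norhimachal-2-en-7-one
Product: 13 (1S,6R,7S)-himachal-2-en-7-ol
Conditions: MeMgBr, CeCl3, THF, −78 to 0 °C; aq NH4Cl
Reagents that add atoms: methylmagnesium bromide, C[Mg]Br
Why: Grignard 1,2-addition (CeCl3 suppresses enolisation and C6 epimerisation) should occur from the convex α face, syn to H-6 and anti to the C5 methylene of the cis-fused system, placing the methyl α and the hydroxyl β (7S).

**Step 7**
Reactants: 13 (1S,6R,7S)-himachal-2-en-7-ol
Product: 14 (1S,4R,6R,7S)-himachal-2-ene-4,7-diol
Conditions: SeO2 (0.3 equiv), t-BuOOH, CH2Cl2, 0 °C to rt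
Reagents that add atoms: selenium dioxide, O=[Se]=O; tert-butyl hydroperoxide, CC(C)(C)OO
Why: Selenium dioxide allylic hydroxylation (ene reaction, then 2,3-sigmatropic shift) is expected at the ring CH2 next to the more substituted alkene carbon (C4), with both suprafacial events on the open α face away from the β-oriented C11 and C7, giving the 4α (4R) alcohol.

**Step 8**
Reactants: 15 3-hydroxy-4-methoxybenzoic acid
Product: 16 3-acetoxy-4-methoxybenzoic acid
Conditions: Ac2O, pyridine, rt; then H2O
Reagents that add atoms: acetic anhydride, CC(=O)OC(C)=O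
Why: O-Acetylation protects the phenol, and the mixed anhydride formed at the carboxyl group is hydrolysed back to the acid on aqueous work-up.

**Step 9**
Reactants: 14 (1S,4R,6R,7S)-himachal-2-ene-4,7-diol; 16 3-acetoxy-4-methoxybenzoic acid
Product: 18 (1S,4R,6R,7S)-7-hydroxyhimachal-2-en-4-yl 3-hydroxy-4-methoxybenzoate, via acetyl-protected ester 17 (not isolated)
Conditions: EDC·HCl, DMAP (cat.), CH2Cl2, rt; then pyrrolidine, 0 °C
Reagents that add atoms: none
Why: Steglich esterification acylates only the secondary allylic hydroxyl (the tertiary C7 hydroxyl is inert) with retention at C4, and pyrrolidine then removes the much more electrophilic aryl acetate by aminolysis without cleaving the alkyl benzoate.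

**Compound list**
1 | 2-methylpropanenitrile (isobutyronitrile) | CC(C)C#N | starting material
2 | 4-bromo-1,1,1-trimethoxybutane (trimethyl 4-bromoorthobutyrate) | COC(CCCBr)(OC)OC | starting material
3 | 6,6,6-trimethoxy-2,2-dimethylhexanenitrile | COC(CCCC(C)(C)C#N)(OC)OC | intermediate
4 | N-(diisobutylaluminio)-6,6,6-trimethoxy-2,2-dimethylhexan-1-imine (not isolated) | COC(CCCC(C)(C)C=N[Al](CC(C)C)CC(C)C)(OC)OC | intermediate
5 | methyl 5,5-dimethyl-6-oxohexanoate | COC(=O)CCCC(C)(C)C=O | intermediate
6 | diethyl (2-methylprop-2-en-1-yl)phosphonate | CCOP(=O)(CC(C)=C)OCC | starting material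
7 | methyl (6E)-5,5,8-trimethylnona-6,8-dienoate | COC(=O)CCCC(C)(C)/C=C/C(C)=C | intermediate
8 | (6E)-N-methoxy-N,5,5,8-tetramethylnona-6,8-dienamide (not isolated) | CON(C)C(=O)CCCC(C)(C)/C=C/C(C)=C | intermediate
9 | (8E)-7,7,10-trimethylundeca-1,8,10-trien-3-one | C=CC(=O)CCCC(C)(C)/C=C/C(C)=C | intermediate
10 | iminium perchlorate formed from the carbonyl of 9 and N1 of the (2S,5S)-imidazolidinone catalyst, C=N geometry not fixed (not isolated) | CN1[C@@H](c2ccc(C)o2)[N+](=C(C=C)CCCC(C)(C)/C=C/C(C)=C)[C@@H](Cc2ccccc2)C1=O.[O-]Cl(=O)(=O)=O | intermediate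
11 | iminium perchlorate of cycloadduct 12 with the same catalyst (not isolated) | CN1[C@@H](c2ccc(C)o2)[N+](=C2CCCC(C)(C)[C@H]3C=C(C)CC[C@@H]23)[C@@H](Cc2ccccc2)C1=O.[O-]Cl(=O)(=O)=O | intermediate
12 | (1S,6R)-14-norhimachal-2-en-7-one, i.e. (4aR,9aS)-2,9,9-trimethyl-3,4,4a,6,7,8,9,9a-octahydro-5H-benzo[7]annulen-5-one, cis-fused | C1C[C@@H]2[C@H](C=C1C)C(C)(C)CCCC2=O | intermediate
13 | (1S,6R,7S)-himachal-2-en-7-ol, i.e. (4aR,5S,9aS)-2,5,9,9-tetramethyl-3,4,4a,6,7,8,9,9a-octahydro-5H-benzo[7]annulen-5-ol, 7-OH β | C1C[C@@H]2[C@H](C=C1C)C(C)(C)CCC[C@]2(C)O | intermediate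
14 | (1S,4R,6R,7S)-himachal-2-ene-4,7-diol, 4-OH α, 7-OH β | O[C@@H]1C[C@@H]2[C@H](C=C1C)C(C)(C)CCC[C@]2(C)O | intermediate
15 | 3-hydroxy-4-methoxybenzoic acid (isovanillic acid) | COc1ccc(C(=O)O)cc1O | starting material
16 | 3-acetoxy-4-methoxybenzoic acid | COc1ccc(C(=O)O)cc1OC(C)=O | intermediate
17 | (1S,4R,6R,7S)-7-hydroxyhimachal-2-en-4-yl 3-acetoxy-4-methoxybenzoate (not isolated) | COc1ccc(C(=O)O[C@@H]2C[C@@H]3[C@H](C=C2C)C(C)(C)CCC[C@]3(C)O)cc1OC(C)=O | intermediate
18 | (1S,4R,6R,7S)-7-hydroxyhimachal-2-en-4-yl 3-hydroxy-4-methoxybenzoate (CNP0210711.3) | COc1ccc(C(=O)O[C@@H]2C[C@@H]3[C@H](C=C2C)C(C)(C)CCC[C@]3(C)O)cc1O | target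

**Step count**
Total: 9 steps. Longest linear sequence: 8 steps (steps 1–7 and 9); step 8 is a one-step side branch.

**Three steps most likely to fail**

Step 5 (the proposed new cycloaddition). The seven-membered ring closure may be slow under iminium catalysis, the enantioselectivity may be low, or the sense of induction may be opposite to the one predicted (in that case the (2R,5R) catalyst would be tried first). The fallback sets out from trienone 9 and uses known chemistry: a thermal (toluene, 180 °C, sealed tube) or Me2AlCl-promoted (CH2Cl2, −78 to 0 °C) racemic intramolecular Diels–Alder reaction gives the racemic cis-fused ketone F1. Its enantiomers are separated by preparative chromatography on a chiral stationary phase, and the (1S,6R) enantiomer rejoins the route at 12.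

Step 6 (facial selectivity at C7). If the Grignard reagent adds from the β face and gives the 7-epimer, the fallback sets out from ketone 12. Wittig methylenation (Ph3P=CH2, THF) gives the exocyclic alkene (1S,6R)-himachala-2,7(14)-diene F2. Markovnikov radical hydration of the 1,1-disubstituted alkene in preference to the trisubstituted ring alkene (Mn(dpm)3 cat., PhSiH3, O2, i-PrOH/CH2Cl2, 0 °C; then PPh3) then delivers oxygen to the face the Grignard reagent had used. This gives the opposite C7 configuration and rejoins the route at 13.

Step 7 (site and face selectivity of the allylic hydroxylation, over-oxidation). The fallback sets out from alcohol 13. Allylic oxidation to the enone (Rh2(cap)4 cat., t-BuOOH, CH2Cl2) gives (1S,6R,7S)-7-hydroxyhimachal-2-en-4-one F3. Luche reduction (NaBH4, CeCl3·7H2O, MeOH, −78 °C) with hydride delivery from the open α face gives the 4β-alcohol (1S,4S,6R,7S)-himachal-2-ene-4,7-diol F4. Mitsunobu esterification of F4 with unprotected isovanillic acid 15 (PPh3, DIAD, THF, 0 °C) inverts C4, the carboxylic acid being far more acidic than the phenol. This rejoins the route directly at target 18 and makes step 8 unnecessary.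

**Further compounds**
F1 | step 5 | racemic cis-14-norhimachal-2-en-7-one (1:1 mixture of 12 and its enantiomer) | C1C[C@@H]2[C@H](C=C1C)C(C)(C)CCCC2=O.C1C[C@H]2[C@@H](C=C1C)C(C)(C)CCCC2=O
F2 | step 6 | (1S,6R)-himachala-2,7(14)-diene | C1C[C@@H]2[C@H](C=C1C)C(C)(C)CCCC2=C
F3 | step 7 | (1S,6R,7S)-7-hydroxyhimachal-2-en-4-one | O=C1C[C@@H]2[C@H](C=C1C)C(C)(C)CCC[C@]2(C)O
F4 | step 7 | (1S,4S,6R,7S)-himachal-2-ene-4,7-diol | O[C@H]1C[C@@H]2[C@H](C=C1C)C(C)(C)CCC[C@]2(C)O
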